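The route rests on cutting the C3–C4 bond of ring B. Ring B is a benzene-1,3-diol whose hydroxyls on C3 and C5 flank the ring C oxygen on C4, with the ring A oxygen on C1: a folded triketide whose middle carbonyl is an aryl enol ether. In one operation, methoxide should open a 2-pyrone and a Claisen condensation should re-close it as this arene, with both hindered ethers to rings A and C already in place. The precursor is a 2-pyrone carrying the ring A aryloxy group on C4 and, on C6, a CH2 group bound to the C1 oxygen of a ring C unit that already bears ring D with a bromine.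

Key step: step 12

Remarks before the steps
- Rings are lettered A to G from the 2,4,6-trihydroxyphenyl end to the 3,4,5-trihydroxyphenyl end.
  - Ring B: C1 carries the oxygen to ring A, C3 and C5 the hydroxyls, C4 the oxygen to ring C.
  - Rings C and E: C1 and C2 carry the two ether oxygens (ring C: C1 to ring B, C2 to ring D; ring E: C1 to ring D, C2 to ring F), and C3 to C5 the hydroxyls.
  - Ring D: C1 oxygen to ring C, C3 and C4 hydroxyls, C5 oxygen to ring E.
  - Ring F: C1 oxygen to ring E, C3 and C5 hydroxyls, C4 oxygen to ring G.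
- The target has no stereocentre, so no step has to set one.
- Assumption: the seven building blocks marked as starting materials in the compound list are purchased.
- Design choices:
  - All 18 hydroxyls travel as methyl ethers.
  - The C2 oxygen of ring C enters the key step already as its ring D aryl ether (bromine on C5 of ring D) and not under a temporary group. This doubly flanked ether is therefore made on a monocyclic phenol, and nothing has to be unmasked between ring closure and fragment union.
  - A Weinreb amide replaces an aryloxyacetyl chloride, which could close onto its own electron-rich ring.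
- Correction of a descriptor: the opened ester in the key step keeps the ester and the ketone chain cis across the double bond. By the sequence rules this is the E isomer, because the aryloxy group outranks the chain.

Step 1
Reactants: 1 3,4,5-trimethoxyphenol
Product: 2 2-hydroxy-4,5,6-trimethoxybenzaldehyde
Conditions: MgCl2, Et3N, (CH2O)n, MeCN, 80 °C
Reagents that add atoms: paraformaldehyde as formaldehyde, C=O
Why: Magnesium phenoxide-directed ortho-formylation (Casnati–Skattebøl type) delivers formaldehyde next to the hydroxyl, and since the two ortho positions of 1 are equivalent and the para position is blocked only one aldehyde can form.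

Step 2
Reactants: 2 2-hydroxy-4,5,6-trimethoxybenzaldehyde; 3 2-chloro-N-methoxy-N-methylacetamide
Product: 4 2-(2-formyl-3,4,5-trimethoxyphenoxy)-N-methoxy-N-methylacetamide
Conditions: K2CO3, DMF, 60 °C
Reagents that add atoms: none
Why: Williamson ether synthesis in which the phenoxide displaces chloride from the activated α-chloro amide, tying the C1 oxygen of ring C to the two carbons that will become C4 and C5 of ring B.

Step 3
Reactants: 4 2-(2-formyl-3,4,5-trimethoxyphenoxy)-N-methoxy-N-methylacetamide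
Product: 6 2-(2-hydroxy-3,4,5-trimethoxyphenoxy)-N-methoxy-N-methylacetamide, via aryl formate 5 (not isolated)
Conditions: mCPBA, CH2Cl2, 0 °C to rt; NaHCO3 wash; then K2CO3 (cat.), MeOH, rt
Reagents that add atoms: mCPBA (3-chloroperoxybenzoic acid), O=C(OO)c1cccc(Cl)c1
Why: Baeyer–Villiger oxidation (Dakin type) in which the electron-rich aryl group migrates in preference to hydrogen, followed by methanolysis of the formate, turns the aldehyde carbon into the C2 hydroxyl of ring C.

Step 4
Reactants: 7 2-bromo-6-methoxyphenol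
Product: 8 2-bromo-4-iodo-6-methoxyphenol
Conditions: NIS, TsOH (cat.), MeCN, rt
Reagents that add atoms: N-iodosuccinimide, O=C1CCC(=O)N1I
Why: Electrophilic aromatic iodination goes para to the free hydroxyl, the strongest director, because both of its ortho positions are occupied.

Step 5
Reactants: 8 2-bromo-4-iodo-6-methoxyphenol
Product: 9 1-bromo-5-iodo-2,3-dimethoxybenzene
Conditions: MeI, K2CO3, acetone, 56 °C
Reagents that add atoms: iodomethane, CI
Why: Williamson O-methylation gives the ring D building block with iodine on the future C1 and bromine on the future C5.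

Step 6
Reactants: 6 2-(2-hydroxy-3,4,5-trimethoxyphenoxy)-N-methoxy-N-methylacetamide; 9 1-bromo-5-iodo-2,3-dimethoxybenzene
Product: 10 2-[2-(3-bromo-4,5-dimethoxyphenoxy)-3,4,5-trimethoxyphenoxy]-N-methoxy-N-methylacetamide
Conditions: CuI (cat.), picolinic acid (cat.), K3PO4, DMSO, 80 °C
Reagents that add atoms: none
Why: Ullmann ether synthesis in which the doubly ortho-substituted phenoxide couples at the unhindered C–I bond, which reacts well before the C–Br bond, so the hindered ring C to ring D ether is made on a small molecule and the bromine is kept.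

Step 7
Reactants: 10 2-[2-(3-bromo-4,5-dimethoxyphenoxy)-3,4,5-trimethoxyphenoxy]-N-methoxy-N-methylacetamide; 11 2,2,6-trimethyl-4H-1,3-dioxin-4-one
Product: 12 6-{3-[2-(3-bromo-4,5-dimethoxyphenoxy)-3,4,5-trimethoxyphenoxy]-2-oxopropyl}-2,2-dimethyl-4H-1,3-dioxin-4-one
Conditions: 11 and LiN(SiMe3)2 (slight excess of 11), THF, −78 °C; then 10, −78 to −20 °C; aq. NH4Cl
Reagents that add atoms: none
Why: Claisen-type C-acylation in which the lithium dienolate of 11 adds through its γ-carbon to the Weinreb amide and the chelated tetrahedral adduct lasts until work-up, which prevents over-addition and proton transfer from the keto dioxinone.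

Step 8
Reactants: 12 6-{3-[2-(3-bromo-4,5-dimethoxyphenoxy)-3,4,5-trimethoxyphenoxy]-2-oxopropyl}-2,2-dimethyl-4H-1,3-dioxin-4-one
Product: 14 6-{[2-(3-bromo-4,5-dimethoxyphenoxy)-3,4,5-trimethoxyphenoxy]methyl}-4-hydroxy-2H-pyran-2-one, via acylketene 13 (not isolated)
Conditions: toluene, 110 °C
Reagents that add atoms: none
Why: Thermolysis expels acetone in a retro-hetero-Diels–Alder reaction and the acylketene is trapped by the enol oxygen of the δ-ketone, a standard lactonisation that gives the 4-hydroxy-2-pyrone with the aryloxymethyl group on C6.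

Step 9
Reactants: 14 6-{[2-(3-bromo-4,5-dimethoxyphenoxy)-3,4,5-trimethoxyphenoxy]methyl}-4-hydroxy-2H-pyran-2-one
Product: 15 6-{[2-(3-bromo-4,5-dimethoxyphenoxy)-3,4,5-trimethoxyphenoxy]methyl}-2-oxo-2H-pyran-4-yl 4-methylbenzenesulfonate
Conditions: TsCl, Et3N, CH2Cl2, 0 °C to rt
Reagents that add atoms: 4-toluenesulfonyl chloride, Cc1ccc(cc1)S(Cl)(=O)=O
Why: O-Sulfonylation of the acidic 4-hydroxyl (a vinylogous carboxylic acid) gives the 4-tosyloxy-2-pyrone, a vinylogous mixed anhydride whose C4 is activated for substitution.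

Step 10
Reactants: 16 2,4,6-trimethoxybenzaldehyde
Product: 18 2,4,6-trimethoxyphenol, via aryl formate 17 (not isolated)
Conditions: mCPBA, CH2Cl2, 0 °C to rt; NaHCO3 wash; then K2CO3 (cat.), MeOH, rt
Reagents that add atoms: mCPBA (3-chloroperoxybenzoic acid), O=C(OO)c1cccc(Cl)c1
Why: Baeyer–Villiger oxidation (Dakin type) of the electron-rich aldehyde and methanolysis of the formate give the ring A phenol.

Step 11
Reactants: 15 6-{[2-(3-bromo-4,5-dimethoxyphenoxy)-3,4,5-trimethoxyphenoxy]methyl}-2-oxo-2H-pyran-4-yl 4-methylbenzenesulfonate; 18 2,4,6-trimethoxyphenol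
Product: 19 6-{[2-(3-bromo-4,5-dimethoxyphenoxy)-3,4,5-trimethoxyphenoxy]methyl}-4-(2,4,6-trimethoxyphenoxy)-2H-pyran-2-one
Conditions: K2CO3, MeCN, rt to 40 °C
Reagents that add atoms: none
Why: Addition–elimination (vinylogous acyl substitution) in which the phenoxide adds to C4, activated by the lactone carbonyl, and tosylate leaves, so the ether between ring A and the future C1 of ring B is made at an sp2 carbon without metal catalysis despite the two ortho methoxy groups.

Step 12
Reactants: 19 6-{[2-(3-bromo-4,5-dimethoxyphenoxy)-3,4,5-trimethoxyphenoxy]methyl}-4-(2,4,6-trimethoxyphenoxy)-2H-pyran-2-one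
Product: 21 2-[2-(3-bromo-4,5-dimethoxyphenoxy)-3,4,5-trimethoxyphenoxy]-5-(2,4,6-trimethoxyphenoxy)benzene-1,3-diol, via open-chain keto ester 20 (not isolated)
Conditions: NaOMe (excess), dry MeOH, 65 °C then 110 °C (sealed tube); aq. HCl
Reagents that add atoms: none
Why: Proposed new method: methoxide should add to the lactone carbonyl (pyrone C2) and open the ring to keto ester 20, in which the ester and the ketone chain stay cis across the former C3=C4 bond (the E isomer); the carbanion at the aryloxy-bearing CH2 beside the ketone then attacks the ester carbon, methoxide leaves, and the cyclohexenedione tautomerises to the resorcinol dianion, which makes the sequence irreversible. The closest known reaction type is the alkoxide-induced ring opening and Claisen recyclisation of 4-alkoxy-6-methyl-2-pyrones to phloroglucinol monoethers, which has not been shown with a 4-aryloxy group or with an aryloxy-substituted nucleophilic carbon. Ring B closes by a 6-(enolendo)-exo-trig Claisen condensation that forms its C3–C4 bond, and no stereocentre is created. The site of closure is fixed by the chain, since only this carbanion reaches the ester through a six-membered transition state, and its aryloxy substituent makes the CH2 more acidic than the methyl group of the known substrates. The step needs methoxide to attack C2 and not C4, where it would expel the ring A phenoxide; the acyl character of C2 and the two ortho methoxy groups of ring A, which sit over both faces of C4, should secure this.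

Step 13
Reactants: 21 2-[2-(3-bromo-4,5-dimethoxyphenoxy)-3,4,5-trimethoxyphenoxy]-5-(2,4,6-trimethoxyphenoxy)benzene-1,3-diol
Product: 22 1-bromo-5-{2-[2,6-dimethoxy-4-(2,4,6-trimethoxyphenoxy)phenoxy]-4,5,6-trimethoxyphenoxy}-2,3-dimethoxybenzene (ABCD bromide)
Conditions: MeI, K2CO3, DMF, rt
Reagents that add atoms: iodomethane, CI
Why: Williamson O-methylation of both ring B phenols leaves the C–Br bond of ring D as the only reactive site for the fragment union.

Step 14
Reactants: 2 2-hydroxy-4,5,6-trimethoxybenzaldehyde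
Product: 23 2-(benzyloxy)-4,5,6-trimethoxybenzaldehyde
Conditions: BnBr, K2CO3, DMF, rt
Reagents that add atoms: benzyl bromide, BrCc1ccccc1
Why: Williamson benzylation puts a temporary benzyl group on the oxygen that becomes the C1 oxygen of ring E.

Step 15
Reactants: 23 2-(benzyloxy)-4,5,6-trimethoxybenzaldehyde
Product: 25 6-(benzyloxy)-2,3,4-trimethoxyphenol, via aryl formate 24 (not isolated)
Conditions: mCPBA, CH2Cl2, 0 °C to rt; NaHCO3 wash; then K2CO3 (cat.), MeOH, rt
Reagents that add atoms: mCPBA (3-chloroperoxybenzoic acid), O=C(OO)c1cccc(Cl)c1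
Why: Baeyer–Villiger oxidation (Dakin type) with migration of the tetraoxygenated aryl group, then formate methanolysis, converts the aldehyde carbon into the C2 hydroxyl of ring E.

Step 16
Reactants: 26 4-bromo-2,6-dimethoxyphenol; 27 5-iodo-1,2,3-trimethoxybenzene
Product: 28 5-bromo-1,3-dimethoxy-2-(3,4,5-trimethoxyphenoxy)benzene (FG bromide)
Conditions: CuI (cat.), picolinic acid (cat.), K3PO4, DMSO, 80 °C
Reagents that add atoms: none
Why: Ullmann ether synthesis in which the hindered phenoxide of 26 couples with the unhindered aryl iodide, while its own C–Br bond, para to the phenoxide oxygen and less reactive than C–I, is kept as the handle on C1 of ring F.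

Step 17
Reactants: 25 6-(benzyloxy)-2,3,4-trimethoxyphenol; 28 5-bromo-1,3-dimethoxy-2-(3,4,5-trimethoxyphenoxy)benzene
Product: 29 1-(benzyloxy)-2-[3,5-dimethoxy-4-(3,4,5-trimethoxyphenoxy)phenoxy]-3,4,5-trimethoxybenzene
Conditions: CuI (cat.), picolinic acid (cat.), K3PO4, DMSO, 110 °C
Reagents that add atoms: none
Why: Ullmann ether synthesis between the doubly ortho-substituted phenol and the unhindered aryl bromide forms the ring E to ring F ether, with picolinic acid as a ligand suited to hindered phenols.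

Step 18
Reactants: 29 1-(benzyloxy)-2-[3,5-dimethoxy-4-(3,4,5-trimethoxyphenoxy)phenoxy]-3,4,5-trimethoxybenzene
Product: 30 2-[3,5-dimethoxy-4-(3,4,5-trimethoxyphenoxy)phenoxy]-3,4,5-trimethoxyphenol (EFG phenol)
Conditions: H2 (1 atm), Pd/C, EtOAc–MeOH, rt
Reagents that add atoms: none
Why: Catalytic hydrogenolysis cleaves only the benzyl ether, since methyl and diaryl ethers are inert and no halogen is present, and frees the C1 hydroxyl of ring E.

Step 19
Reactants: 22 1-bromo-5-{2-[2,6-dimethoxy-4-(2,4,6-trimethoxyphenoxy)phenoxy]-4,5,6-trimethoxyphenoxy}-2,3-dimethoxybenzene; 30 2-[3,5-dimethoxy-4-(3,4,5-trimethoxyphenoxy)phenoxy]-3,4,5-trimethoxyphenol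
Product: 31 1-{2-[2,6-dimethoxy-4-(2,4,6-trimethoxyphenoxy)phenoxy]-4,5,6-trimethoxyphenoxy}-3-{2-[3,5-dimethoxy-4-(3,4,5-trimethoxyphenoxy)phenoxy]-3,4,5-trimethoxyphenoxy}-4,5-dimethoxybenzene (octadecamethyl ether of the target)
Conditions: CuI (cat.), picolinic acid (cat.), K3PO4, DMSO, 110 °C
Reagents that add atoms: none
Why: Ullmann ether synthesis joins the fragments through a phenol with one ortho substituent and a bromide with one ortho methoxy group, a pairing within the scope of CuI and picolinic acid, and neither partner carries another reactive group.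

Step 20
Reactants: 31 octadecamethyl ether of the target
Product: 32 CNP0130704.0 (all 18 hydroxyls free)
Conditions: BBr3 (excess), CH2Cl2, −78 °C to rt, argon; then H2O, 0 °C
Reagents that add atoms: none
Why: Lewis acid-mediated cleavage of aryl methyl ethers, in which BBr3 binds each methoxy oxygen and bromide removes the methyl group by SN2 attack, leaves the six diaryl ether bonds intact because they offer no sp3 carbon, and hydrolysis of the borates frees the hydroxyls.

Compound list
1 | 3,4,5-trimethoxyphenol | COc1cc(O)cc(OC)c1OC | starting material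
2 | 2-hydroxy-4,5,6-trimethoxybenzaldehyde | O=Cc1c(O)cc(OC)c(OC)c1OC | intermediate
3 | 2-chloro-N-methoxy-N-methylacetamide | CON(C)C(=O)CCl | starting material
4 | 2-(2-formyl-3,4,5-trimethoxyphenoxy)-N-methoxy-N-methylacetamide | CON(C)C(=O)COc1cc(OC)c(OC)c(OC)c1C=O | intermediate
5 | 2-[2-(formyloxy)-3,4,5-trimethoxyphenoxy]-N-methoxy-N-methylacetamide (not isolated) | CON(C)C(=O)COc1cc(OC)c(OC)c(OC)c1OC=O | intermediate
6 | 2-(2-hydroxy-3,4,5-trimethoxyphenoxy)-N-methoxy-N-methylacetamide | CON(C)C(=O)COc1cc(OC)c(OC)c(OC)c1O | intermediate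
7 | 2-bromo-6-methoxyphenol | COc1cccc(Br)c1O | starting material
8 | 2-bromo-4-iodo-6-methoxyphenol | COc1cc(I)cc(Br)c1O | intermediate
9 | 1-bromo-5-iodo-2,3-dimethoxybenzene | COc1cc(I)cc(Br)c1OC | intermediate
10 | 2-[2-(3-bromo-4,5-dimethoxyphenoxy)-3,4,5-trimethoxyphenoxy]-N-methoxy-N-methylacetamide | CON(C)C(=O)COc1cc(OC)c(OC)c(OC)c1Oc1cc(OC)c(OC)c(Br)c1 | intermediate
11 | 2,2,6-trimethyl-4H-1,3-dioxin-4-one | CC1=CC(=O)OC(C)(C)O1 | starting material
12 | 6-{3-[2-(3-bromo-4,5-dimethoxyphenoxy)-3,4,5-trimethoxyphenoxy]-2-oxopropyl}-2,2-dimethyl-4H-1,3-dioxin-4-one | CC1(C)OC(=O)C=C(CC(=O)COc2cc(OC)c(OC)c(OC)c2Oc2cc(OC)c(OC)c(Br)c2)O1 | intermediate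
13 | 6-[2-(3-bromo-4,5-dimethoxyphenoxy)-3,4,5-trimethoxyphenoxy]hex-1-ene-1,3,5-trione (acylketene, not isolated) | O=C=CC(=O)CC(=O)COc1cc(OC)c(OC)c(OC)c1Oc1cc(OC)c(OC)c(Br)c1 | intermediate
14 | 6-{[2-(3-bromo-4,5-dimethoxyphenoxy)-3,4,5-trimethoxyphenoxy]methyl}-4-hydroxy-2H-pyran-2-one | O=c1cc(O)cc(COc2cc(OC)c(OC)c(OC)c2Oc2cc(OC)c(OC)c(Br)c2)o1 | intermediate
15 | 6-{[2-(3-bromo-4,5-dimethoxyphenoxy)-3,4,5-trimethoxyphenoxy]methyl}-2-oxo-2H-pyran-4-yl 4-methylbenzenesulfonate | Cc1ccc(cc1)S(=O)(=O)Oc1cc(COc2cc(OC)c(OC)c(OC)c2Oc2cc(OC)c(OC)c(Br)c2)oc(=O)c1 | intermediate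
16 | 2,4,6-trimethoxybenzaldehyde | COc1cc(OC)c(C=O)c(OC)c1 | starting material
17 | 2,4,6-trimethoxyphenyl formate (not isolated) | COc1cc(OC)c(OC=O)c(OC)c1 | intermediate
18 | 2,4,6-trimethoxyphenol | COc1cc(OC)c(O)c(OC)c1 | intermediate
19 | 6-{[2-(3-bromo-4,5-dimethoxyphenoxy)-3,4,5-trimethoxyphenoxy]methyl}-4-(2,4,6-trimethoxyphenoxy)-2H-pyran-2-one (key-step precursor) | O=c1cc(Oc2c(OC)cc(OC)cc2OC)cc(COc2cc(OC)c(OC)c(OC)c2Oc2cc(OC)c(OC)c(Br)c2)o1 | intermediate
20 | methyl (2E)-6-[2-(3-bromo-4,5-dimethoxyphenoxy)-3,4,5-trimethoxyphenoxy]-5-oxo-3-(2,4,6-trimethoxyphenoxy)hex-2-enoate (not isolated) | COC(=O)/C=C(/Oc1c(OC)cc(OC)cc1OC)CC(=O)COc1cc(OC)c(OC)c(OC)c1Oc1cc(OC)c(OC)c(Br)c1 | intermediate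
21 | 2-[2-(3-bromo-4,5-dimethoxyphenoxy)-3,4,5-trimethoxyphenoxy]-5-(2,4,6-trimethoxyphenoxy)benzene-1,3-diol (key-step product) | Oc1cc(Oc2c(OC)cc(OC)cc2OC)cc(O)c1Oc1cc(OC)c(OC)c(OC)c1Oc1cc(OC)c(OC)c(Br)c1 | intermediate
22 | 1-bromo-5-{2-[2,6-dimethoxy-4-(2,4,6-trimethoxyphenoxy)phenoxy]-4,5,6-trimethoxyphenoxy}-2,3-dimethoxybenzene (ABCD bromide) | COc1cc(Oc2c(OC)cc(OC)cc2OC)cc(OC)c1Oc1cc(OC)c(OC)c(OC)c1Oc1cc(OC)c(OC)c(Br)c1 | intermediate
23 | 2-(benzyloxy)-4,5,6-trimethoxybenzaldehyde | O=Cc1c(OCc2ccccc2)cc(OC)c(OC)c1OC | intermediate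
24 | 6-(benzyloxy)-2,3,4-trimethoxyphenyl formate (not isolated) | O=COc1c(OCc2ccccc2)cc(OC)c(OC)c1OC | intermediate
25 | 6-(benzyloxy)-2,3,4-trimethoxyphenol | Oc1c(OCc2ccccc2)cc(OC)c(OC)c1OC | intermediate
26 | 4-bromo-2,6-dimethoxyphenol | COc1cc(Br)cc(OC)c1O | starting material
27 | 5-iodo-1,2,3-trimethoxybenzene | COc1cc(I)cc(OC)c1OC | starting material
28 | 5-bromo-1,3-dimethoxy-2-(3,4,5-trimethoxyphenoxy)benzene (FG bromide) | COc1cc(Br)cc(OC)c1Oc1cc(OC)c(OC)c(OC)c1 | intermediate
29 | 1-(benzyloxy)-2-[3,5-dimethoxy-4-(3,4,5-trimethoxyphenoxy)phenoxy]-3,4,5-trimethoxybenzene | COc1cc(Oc2c(OCc3ccccc3)cc(OC)c(OC)c2OC)cc(OC)c1Oc1cc(OC)c(OC)c(OC)c1 | intermediate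
30 | 2-[3,5-dimethoxy-4-(3,4,5-trimethoxyphenoxy)phenoxy]-3,4,5-trimethoxyphenol (EFG phenol) | COc1cc(Oc2c(O)cc(OC)c(OC)c2OC)cc(OC)c1Oc1cc(OC)c(OC)c(OC)c1 | intermediate
31 | 1-{2-[2,6-dimethoxy-4-(2,4,6-trimethoxyphenoxy)phenoxy]-4,5,6-trimethoxyphenoxy}-3-{2-[3,5-dimethoxy-4-(3,4,5-trimethoxyphenoxy)phenoxy]-3,4,5-trimethoxyphenoxy}-4,5-dimethoxybenzene (octadecamethyl ether of the target) | COc1cc(OC)c(Oc2cc(OC)c(Oc3cc(OC)c(OC)c(OC)c3Oc3cc(OC)c(OC)c(Oc4cc(OC)c(OC)c(OC)c4Oc4cc(OC)c(Oc5cc(OC)c(OC)c(OC)c5)c(OC)c4)c3)c(OC)c2)c(OC)c1 | intermediate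
32 | CNP0130704.0: the compound 31 with all 18 methoxy groups as free hydroxyls | Oc1cc(O)c(Oc2cc(O)c(Oc3cc(O)c(O)c(O)c3Oc3cc(O)c(O)c(Oc4cc(O)c(O)c(O)c4Oc4cc(O)c(Oc5cc(O)c(O)c(O)c5)c(O)c4)c3)c(O)c2)c(O)c1 | target

Total step count: 20. Longest linear sequence: 12 steps (steps 1, 2, 3, 6, 7, 8, 9, 11, 12, 13, 19, 20).

Steps most likely to fail

1. Step 12. Methoxide may add to C4 of the pyrone, or to the β-carbon of the opened enoate, and expel the ring A phenoxide. The opened keto ester may also fragment by retro-Claisen attack at the ketone before the carbanion closes the ring. The fallback uses known chemistry and takes ring B from a preformed benzene ring; it sets out from 26 and returns at 22. Purchased 2,3,4-trimethoxyphenol (COc1ccc(O)c(OC)c1OC) would be iodinated next to its hydroxyl (NIS, MeCN) to 6-iodo-2,3,4-trimethoxyphenol F1 and benzylated (BnBr, K2CO3, DMF) to 1-(benzyloxy)-6-iodo-2,3,4-trimethoxybenzene F2. Ullmann coupling of 26 at the C–I bond of F2 (CuI, picolinic acid, K3PO4, DMSO, 80 °C) should give 1-(benzyloxy)-6-(4-bromo-2,6-dimethoxyphenoxy)-2,3,4-trimethoxybenzene F3. A second Ullmann coupling with 18 at 110 °C should give 1-(benzyloxy)-6-[2,6-dimethoxy-4-(2,4,6-trimethoxyphenoxy)phenoxy]-2,3,4-trimethoxybenzene F4. Hydrogenolysis (H2, Pd/C) should give 6-[2,6-dimethoxy-4-(2,4,6-trimethoxyphenoxy)phenoxy]-2,3,4-trimethoxyphenol F5, and a third Ullmann coupling at the C–I bond of 9 (80 °C) should deliver 22.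

2. Step 19. Copper insertion into the electron-rich C–Br bond next to a methoxy group may be slow at this fragment size, so that reduction of the bromide and oxidative loss of the phenol compete at 110 °C. The fallback reverses the polarity at C5 of ring D; it sets out from 22 and returns at 31. Miyaura borylation of 22 (B2pin2, PdCl2(dppf), KOAc, dioxane, 90 °C) should give the pinacol boronate of the ABCD unit F6. Chan–Lam coupling of this boronate with 30 (Cu(OAc)2, pyridine, B(OH)3, 4 Å molecular sieves, MeCN, air, 60 °C) should give 31 under oxidative conditions that need no C–Br activation.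

3. Step 20. Cleavage of the 18 ethers may stop short and leave partial methyl ethers that cannot be separated from the free polyphenol, and the pyrogallol rings may oxidise in air during isolation. The fallback derivatises, purifies and releases; it sets out from 31 and returns at 32. After the BBr3 treatment the crude product would be acetylated without isolation (Ac2O, pyridine, rt) to the octadecaacetate of the target F7, which can be chromatographed on silica and freed from under-cleaved material. Acid-catalysed methanolysis (HCl in degassed MeOH, rt, argon) and evaporation should then give 32.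

Further compounds
F1 | step 12 | 6-iodo-2,3,4-trimethoxyphenol | COc1cc(I)c(O)c(OC)c1OC
F2 | step 12 | 1-(benzyloxy)-6-iodo-2,3,4-trimethoxybenzene | COc1cc(I)c(OCc2ccccc2)c(OC)c1OC
F3 | step 12 | 1-(benzyloxy)-6-(4-bromo-2,6-dimethoxyphenoxy)-2,3,4-trimethoxybenzene | COc1cc(Oc2c(OC)cc(Br)cc2OC)c(OCc2ccccc2)c(OC)c1OC
F4 | step 12 | 1-(benzyloxy)-6-[2,6-dimethoxy-4-(2,4,6-trimethoxyphenoxy)phenoxy]-2,3,4-trimethoxybenzene | COc1cc(Oc2c(OC)cc(Oc3c(OC)cc(OC)cc3OC)cc2OC)c(OCc2ccccc2)c(OC)c1OC
F5 | step 12 | 6-[2,6-dimethoxy-4-(2,4,6-trimethoxyphenoxy)phenoxy]-2,3,4-trimethoxyphenol | COc1cc(Oc2c(OC)cc(Oc3c(OC)cc(OC)cc3OC)cc2OC)c(O)c(OC)c1OC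
F6 | step 19 | pinacol boronate of the ABCD unit (22 with Bpin in place of Br) | COc1cc(Oc2c(OC)cc(OC)cc2OC)cc(OC)c1Oc1cc(OC)c(OC)c(OC)c1Oc1cc(OC)c(OC)c(c1)B1OC(C)(C)C(C)(C)O1
F7 | step 20 | octadecaacetate of the target | CC(=O)Oc1cc(OC(C)=O)c(Oc2cc(OC(C)=O)c(Oc3cc(OC(C)=O)c(OC(C)=O)c(OC(C)=O)c3Oc3cc(OC(C)=O)c(OC(C)=O)c(Oc4cc(OC(C)=O)c(OC(C)=O)c(OC(C)=O)c4Oc4cc(OC(C)=O)c(Oc5cc(OC(C)=O)c(OC(C)=O)c(OC(C)=O)c5)c(OC(C)=O)c4)c3)c(OC(C)=O)c2)c(OC(C)=O)c1
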